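**Retrosynthetic overview**
- The enone of ring B is made last by Saegusa dehydrogenation of a cis-2,3-disubstituted cyclopentanone; the primary acetate comes from selective acylation and the (Z)-side chain from a Wittig reaction on a cis-acetyl group.
- The tertiary diol of ring A comes from OsO4 dihydroxylation of an exocyclic methylene, made from a cyclopentanone whose two cis centres are set by CBS reduction and hydroxyl-directed hydrogenation of a tetrasubstituted cyclopentenone.
- That cyclopentenone (ring A) is closed by intramolecular aldol condensation of a 1,4-diketone, assembled by a Stetter reaction from a ring B aldehyde and a ketal-protected vinyl ketone.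
- The ring B aldehyde is made by the same sequence (Stetter, intramolecular aldol, CBS, directed hydrogenation) from methyl 4-oxobutanoate and methyl vinyl ketone.
- Ring B is formed first, ring A second; three side branches (vinyl ketone, phosphonium salt, dimethyltitanocene) join the main line.

Assumption: a sequence run without isolating its intermediate counts as one step (the intermediate is still numbered), and making a reagent whose carbon ends up in the target counts as a step.

Locants C1, C2, C3 refer to ring A (C1 bears the oxygen) and C1′, C2′, C5′ to the ring B cyclopentyl unit.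

**Step 1**
Reactants: 1 methyl 4-oxobutanoate; 2 but-3-en-2-one
Product: 4 methyl 2-(2-methyl-5-oxocyclopent-1-en-1-yl)acetate, via methyl 4,7-dioxooctanoate 3 (not isolated)
Conditions: 3-benzyl-5-(2-hydroxyethyl)-4-methylthiazolium chloride (10 mol%), Et3N, 1,4-dioxane, 80 °C; then NaOMe, MeOH, 50 °C
Reagents that add atoms: none
Why: A Stetter reaction adds the aldehyde carbon 1,4 to the enone, and intramolecular aldol condensation of the resulting 1,4-diketone (C5 methylene onto the methyl ketone) then closes ring B as the thermodynamically favoured tetrasubstituted cyclopentenone, which has no stereocentre.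

**Step 2**
Reactants: 4 methyl 2-(2-methyl-5-oxocyclopent-1-en-1-yl)acetate
Product: 5 methyl 2-[(5R)-5-hydroxy-2-methylcyclopent-1-en-1-yl]acetate
Conditions: (S)-2-methyl-CBS-oxazaborolidine (20 mol%), BH3·SMe2, THF, −20 °C; MeOH quench
Reagents that add atoms: none
Why: In this Corey–Bakshi–Shibata reduction the substituted alkene side of the ketone acts as the large group, so the (S)-catalyst delivers hydride to one face and gives the (5R)-allylic alcohol while the ester is untouched.

**Step 3**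
Reactants: 5 methyl 2-[(5R)-5-hydroxy-2-methylcyclopent-1-en-1-yl]acetate
Product: 6 methyl 2-[(1R,2R,5R)-2-hydroxy-5-methylcyclopentyl]acetate
Conditions: [Ir(cod)(PCy3)(py)]PF6 (5 mol%), H2 (4 bar), CH2Cl2, 25 °C
Reagents that add atoms: none
Why: In this hydroxyl-directed hydrogenation the iridium bound to the allylic hydroxyl delivers both hydrogens to the hydroxyl face of the tetrasubstituted alkene, which sets C1 and C5 with the acetate arm and the methyl group cis to each other and trans to the hydroxyl, so no lactone can form.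

**Step 4**
Reactants: 6 methyl 2-[(1R,2R,5R)-2-hydroxy-5-methylcyclopentyl]acetate
Product: 7 methyl 2-[(1R,2R,5R)-2-{[tert-butyl(dimethyl)silyl]oxy}-5-methylcyclopentyl]acetate
Conditions: t-BuMe2SiCl, imidazole, DMF, 25 °C
Reagents that add atoms: tert-butyl(dimethyl)silyl chloride, CC(C)(C)[Si](C)(C)Cl
Why: Silylation of the secondary alcohol (silyl ether protection) masks the hydroxyl for the later oxidation and directed hydrogenation without touching a stereocentre.

**Step 5**
Reactants: 7 methyl 2-[(1R,2R,5R)-2-{[tert-butyl(dimethyl)silyl]oxy}-5-methylcyclopentyl]acetate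
Product: 8 2-[(1R,2R,5R)-2-{[tert-butyl(dimethyl)silyl]oxy}-5-methylcyclopentyl]acetaldehyde
Conditions: i-Bu2AlH (1.1 equiv), CH2Cl2, −78 °C; MeOH, aq. potassium sodium tartrate
Reagents that add atoms: none
Why: Partial ester reduction at −78 °C stops at the aluminium hemiacetal, which gives the aldehyde on work-up, and the stereocentres are beta or further from the carbonyl and are not affected.

**Step 6**
Reactants: 9 ethyl 2-oxopropanoate
Product: 10 ethyl 2-methyl-1,3-dioxolane-2-carboxylate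
Conditions: ethylene glycol, p-TsOH (cat.), toluene, reflux (Dean–Stark)
Reagents that add atoms: ethylene glycol, OCCO
Why: Acid-catalysed ketalisation with azeotropic removal of water masks the ketone, which is far more electrophilic than the ester carbonyl.

**Step 7**
Reactants: 10 ethyl 2-methyl-1,3-dioxolane-2-carboxylate
Product: 11 N-methoxy-N,2-dimethyl-1,3-dioxolane-2-carboxamide
Conditions: MeNH(OMe)·HCl, i-PrMgCl, THF, −20 to 0 °C
Reagents that add atoms: N,O-dimethylhydroxylamine hydrochloride, CNOC.Cl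
Why: The magnesium amide of N,O-dimethylhydroxylamine attacks the ester (Weinreb amide synthesis) and the product is inert to further addition.

**Step 8**
Reactants: 11 N-methoxy-N,2-dimethyl-1,3-dioxolane-2-carboxamide
Product: 12 1-(2-methyl-1,3-dioxolan-2-yl)prop-2-en-1-one
Conditions: CH2=CHMgBr, THF, −78 to 0 °C; inverse quench into cold 1 M HCl
Reagents that add atoms: vinylmagnesium bromide, C=C[Mg]Br
Why: In this Weinreb ketone synthesis the chelated tetrahedral magnesium intermediate survives until the acidic quench, so only one vinyl group adds and the liberated amine cannot add to the vinyl ketone.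

**Step 9**
Reactants: 8 2-[(1R,2R,5R)-2-{[tert-butyl(dimethyl)silyl]oxy}-5-methylcyclopentyl]acetaldehyde; 12 1-(2-methyl-1,3-dioxolan-2-yl)prop-2-en-1-one
Product: 13 1-[(1R,2R,5R)-2-{[tert-butyl(dimethyl)silyl]oxy}-5-methylcyclopentyl]-5-(2-methyl-1,3-dioxolan-2-yl)pentane-2,5-dione
Conditions: 3-benzyl-5-(2-hydroxyethyl)-4-methylthiazolium chloride (20 mol%), Et3N, EtOH, 75 °C
Reagents that add atoms: none
Why: In this Stetter reaction the carbene-derived acyl anion equivalent of the aldehyde adds 1,4 to the unhindered vinyl ketone, and the ring B stereocentres are remote from the reacting carbonyl.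

**Step 10**
Reactants: 13 1-[(1R,2R,5R)-2-{[tert-butyl(dimethyl)silyl]oxy}-5-methylcyclopentyl]-5-(2-methyl-1,3-dioxolan-2-yl)pentane-2,5-dione
Product: 14 2-[(1S,2R,5R)-2-{[tert-butyl(dimethyl)silyl]oxy}-5-methylcyclopentyl]-3-(2-methyl-1,3-dioxolan-2-yl)cyclopent-2-en-1-one
Conditions: NaOEt, EtOH, 60 °C
Reagents that add atoms: none
Why: In this intramolecular aldol condensation the only enolisable carbon that can reach a carbonyl through a five-membered ring is C1 of the chain, which adds to the C5 ketone and dehydrates to the cyclopentenone of ring A; no stereocentre is created and the ring B centres, beta to the carbonyl, are untouched.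

**Step 11**
Reactants: 14 2-[(1S,2R,5R)-2-{[tert-butyl(dimethyl)silyl]oxy}-5-methylcyclopentyl]-3-(2-methyl-1,3-dioxolan-2-yl)cyclopent-2-en-1-one
Product: 15 (1R)-2-[(1S,2R,5R)-2-{[tert-butyl(dimethyl)silyl]oxy}-5-methylcyclopentyl]-3-(2-methyl-1,3-dioxolan-2-yl)cyclopent-2-en-1-ol
Conditions: (S)-2-methyl-CBS-oxazaborolidine (20 mol%), BH3·SMe2, THF, −20 °C; MeOH quench
Reagents that add atoms: none
Why: This Corey–Bakshi–Shibata reduction is catalyst-controlled, the alkene-bearing side again being the large group, so the (S)-catalyst gives the (1R)-allylic alcohol whatever the ring B configuration.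

**Step 12**
Reactants: 15 (1R)-2-[(1S,2R,5R)-2-{[tert-butyl(dimethyl)silyl]oxy}-5-methylcyclopentyl]-3-(2-methyl-1,3-dioxolan-2-yl)cyclopent-2-en-1-ol
Product: 16 (1R,2R,3R)-2-[(1S,2R,5R)-2-{[tert-butyl(dimethyl)silyl]oxy}-5-methylcyclopentyl]-3-(2-methyl-1,3-dioxolan-2-yl)cyclopentan-1-ol
Conditions: [Ir(cod)(PCy3)(py)]PF6 (10 mol%), H2 (10 bar), CH2Cl2, 25 °C
Reagents that add atoms: none
Why: Hydroxyl-directed hydrogenation adds both hydrogens to the face of the tetrasubstituted alkene that carries the free hydroxyl (the other oxygen is silylated), which sets C2 and C3 with ring B and the ketal-bearing group cis to each other and trans to the hydroxyl.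

**Step 13**
Reactants: 17 dichloridobis(cyclopentadienyl)titanium, Cp2TiCl2
Product: 18 dimethylbis(cyclopentadienyl)titanium, Cp2TiMe2
Conditions: MeLi (2.1 equiv), Et2O, 0 to 25 °C
Reagents that add atoms: methyllithium, [Li]C
Why: Salt metathesis replaces both chlorides on titanium by methyl groups and gives the Petasis methylenation reagent.

**Step 14**
Reactants: 16 (1R,2R,3R)-2-[(1S,2R,5R)-2-{[tert-butyl(dimethyl)silyl]oxy}-5-methylcyclopentyl]-3-(2-methyl-1,3-dioxolan-2-yl)cyclopentan-1-ol; 18 dimethylbis(cyclopentadienyl)titanium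
Product: 20 tert-butyl(dimethyl){[(1R,2S,3R)-3-methyl-2-[(1R,5R)-2-methylidene-5-(2-methyl-1,3-dioxolan-2-yl)cyclopentyl]cyclopentyl]oxy}silane, via ring A ketone 19 (not isolated)
Conditions: Dess–Martin periodinane, NaHCO3, CH2Cl2, 0 °C; filtration; then Cp2TiMe2 (2.5 equiv), toluene, 65 °C, dark
Reagents that add atoms: none
Why: Buffered Dess–Martin oxidation gives the epimerisable cis-2,3-disubstituted cyclopentanone, and Petasis methylenation through the titanium methylidene ([2+2] cycloaddition and cycloreversion) is non-basic, so the alpha stereocentre C2 is kept while the exocyclic alkene is installed.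

**Step 15**
Reactants: 20 tert-butyl(dimethyl){[(1R,2S,3R)-3-methyl-2-[(1R,5R)-2-methylidene-5-(2-methyl-1,3-dioxolan-2-yl)cyclopentyl]cyclopentyl]oxy}silane
Product: 22 1-[(1R,2R,3R)-3-hydroxy-2-[(1S,2R,5R)-2-hydroxy-5-methylcyclopentyl]-3-(hydroxymethyl)cyclopentyl]ethan-1-one, via diol 21 (not isolated)
Conditions: OsO4 (2 mol%), N-methylmorpholine N-oxide, THF/H2O, 25 °C; Na2SO3; then 2 M HCl, 25 °C
Reagents that add atoms: N-methylmorpholine N-oxide, C[N+]1([O-])CCOCC1; water, O
Why: In this Upjohn dihydroxylation OsO4 adds by [3+2] cycloaddition to the exocyclic alkene from the face opposite the two cis substituents on C2 and C3, so the tertiary hydroxyl ends trans and the CH2OH group cis to ring B, and aqueous acid then hydrolyses the dioxolane and the silyl ether.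

**Step 16**
Reactants: 23 1-cyclopropylethan-1-one
Product: 24 2-cyclopropylpropan-2-ol
Conditions: MeMgBr, Et2O, 0 to 25 °C; aq. NH4Cl
Reagents that add atoms: methylmagnesium bromide, C[Mg]Br
Why: Grignard 1,2-addition to the ketone gives the tertiary cyclopropylcarbinol.

**Step 17**
Reactants: 24 2-cyclopropylpropan-2-ol
Product: 25 5-bromo-2-methylpent-2-ene
Conditions: 48% aq. HBr, 0 to 25 °C
Reagents that add atoms: hydrogen bromide, Br
Why: In this Julia cyclopropylcarbinyl-to-homoallyl rearrangement the tertiary cyclopropylcarbinyl cation is opened by bromide to give the homoallylic bromide with the trisubstituted alkene.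

**Step 18**
Reactants: 25 5-bromo-2-methylpent-2-ene
Product: 26 (4-methylpent-3-en-1-yl)triphenylphosphonium bromide
Conditions: PPh3, MeCN, reflux
Reagents that add atoms: triphenylphosphine, c1ccc(cc1)P(c1ccccc1)c1ccccc1
Why: SN2 quaternisation of triphenylphosphine by the primary bromide gives the phosphonium salt.

**Step 19**
Reactants: 22 1-[(1R,2R,3R)-3-hydroxy-2-[(1S,2R,5R)-2-hydroxy-5-methylcyclopentyl]-3-(hydroxymethyl)cyclopentyl]ethan-1-one; 26 (4-methylpent-3-en-1-yl)triphenylphosphonium bromide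
Product: 28 (1R,2S,3R)-2-[(1S,2R,5R)-2-hydroxy-5-methylcyclopentyl]-1-(hydroxymethyl)-3-[(2Z)-6-methylhepta-2,5-dien-2-yl]cyclopentan-1-ol, via phosphorus ylide 27 (not isolated)
Conditions: 26 (6 equiv), KN(SiMe3)2 (5.8 equiv), THF, −78 to 0 °C; then 22, −78 to 25 °C
Reagents that add atoms: none
Why: In this Wittig olefination with a non-stabilised, lithium-free ylide, kinetically controlled oxaphosphetane formation places the larger ketone substituent (the ring) cis to the alkyl group of the ylide and so favours the (Z)-trisubstituted alkene, three equivalents of ylide being consumed as base by the hydroxyl groups.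

**Step 20**
Reactants: 28 (1R,2S,3R)-2-[(1S,2R,5R)-2-hydroxy-5-methylcyclopentyl]-1-(hydroxymethyl)-3-[(2Z)-6-methylhepta-2,5-dien-2-yl]cyclopentan-1-ol
Product: 29 [(1R,2S,3R)-1-hydroxy-2-[(1S,2R,5R)-2-hydroxy-5-methylcyclopentyl]-3-[(2Z)-6-methylhepta-2,5-dien-2-yl]cyclopentyl]methyl acetate
Conditions: AcCl (1.1 equiv), 2,4,6-collidine, CH2Cl2, −78 °C
Reagents that add atoms: acetyl chloride, CC(=O)Cl
Why: This acylation is chemoselective because at −78 °C the primary hydroxyl is esterified much faster than the secondary and the hindered tertiary one.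

**Step 21**
Reactants: 29 [(1R,2S,3R)-1-hydroxy-2-[(1S,2R,5R)-2-hydroxy-5-methylcyclopentyl]-3-[(2Z)-6-methylhepta-2,5-dien-2-yl]cyclopentyl]methyl acetate
Product: 33 [(1R,2S,3R)-1-hydroxy-2-[(1S,5R)-5-methyl-2-oxocyclopent-3-en-1-yl]-3-[(2Z)-6-methylhepta-2,5-dien-2-yl]cyclopentyl]methyl acetate, via ring B ketone 30 (not isolated), via bis(trimethylsilyl) enol ether 31 (not isolated), via silyl-protected enone 32 (not isolated)
Conditions: Dess–Martin periodinane, NaHCO3, CH2Cl2, 0 °C; then LiN(i-Pr)2 (2.3 equiv), Me3SiCl (6 equiv), THF, −78 °C; then Pd(OAc)2 (1.2 equiv), MeCN, 25 °C; then aq. citric acid, THF, 0 °C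
Reagents that add atoms: none
Why: Dess–Martin oxidation is followed by Saegusa–Ito dehydrogenation, in which kinetic deprotonation at the unhindered CH2 with internal silyl quench gives the less substituted silyl enol ether (the tertiary hydroxyl is silylated in passing) and divalent palladium turns it into the enone by beta-hydride elimination; the methine C1′ is never deprotonated, so the cis relation to the methyl group set in step 3 is kept.

**Compound list**
1 | methyl 4-oxobutanoate | COC(=O)CCC=O | starting material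
2 | but-3-en-2-one (methyl vinyl ketone) | CC(=O)C=C | starting material
3 | methyl 4,7-dioxooctanoate | COC(=O)CCC(=O)CCC(C)=O | intermediate
4 | methyl 2-(2-methyl-5-oxocyclopent-1-en-1-yl)acetate | COC(=O)CC1=C(C)CCC1=O | intermediate
5 | methyl 2-[(5R)-5-hydroxy-2-methylcyclopent-1-en-1-yl]acetate | COC(=O)CC1=C(C)CC[C@H]1O | intermediate
6 | methyl 2-[(1R,2R,5R)-2-hydroxy-5-methylcyclopentyl]acetate | COC(=O)C[C@H]1[C@H](O)CC[C@H]1C | intermediate
7 | methyl 2-[(1R,2R,5R)-2-{[tert-butyl(dimethyl)silyl]oxy}-5-methylcyclopentyl]acetate | COC(=O)C[C@H]1[C@H](O[Si](C)(C)C(C)(C)C)CC[C@H]1C | intermediate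
8 | 2-[(1R,2R,5R)-2-{[tert-butyl(dimethyl)silyl]oxy}-5-methylcyclopentyl]acetaldehyde | O=CC[C@H]1[C@H](O[Si](C)(C)C(C)(C)C)CC[C@H]1C | intermediate
9 | ethyl 2-oxopropanoate (ethyl pyruvate) | CCOC(=O)C(C)=O | starting material
10 | ethyl 2-methyl-1,3-dioxolane-2-carboxylate | CCOC(=O)C1(C)OCCO1 | intermediate
11 | N-methoxy-N,2-dimethyl-1,3-dioxolane-2-carboxamide | CON(C)C(=O)C1(C)OCCO1 | intermediate
12 | 1-(2-methyl-1,3-dioxolan-2-yl)prop-2-en-1-one | C=CC(=O)C1(C)OCCO1 | intermediate
13 | 1-[(1R,2R,5R)-2-{[tert-butyl(dimethyl)silyl]oxy}-5-methylcyclopentyl]-5-(2-methyl-1,3-dioxolan-2-yl)pentane-2,5-dione | CC1(OCCO1)C(=O)CCC(=O)C[C@H]1[C@H](O[Si](C)(C)C(C)(C)C)CC[C@H]1C | intermediate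
14 | 2-[(1S,2R,5R)-2-{[tert-butyl(dimethyl)silyl]oxy}-5-methylcyclopentyl]-3-(2-methyl-1,3-dioxolan-2-yl)cyclopent-2-en-1-one | O=C1CCC(C2(C)OCCO2)=C1[C@H]1[C@H](O[Si](C)(C)C(C)(C)C)CC[C@H]1C | intermediate
15 | (1R)-2-[(1S,2R,5R)-2-{[tert-butyl(dimethyl)silyl]oxy}-5-methylcyclopentyl]-3-(2-methyl-1,3-dioxolan-2-yl)cyclopent-2-en-1-ol | O[C@@H]1CCC(C2(C)OCCO2)=C1[C@H]1[C@H](O[Si](C)(C)C(C)(C)C)CC[C@H]1C | intermediate
16 | (1R,2R,3R)-2-[(1S,2R,5R)-2-{[tert-butyl(dimethyl)silyl]oxy}-5-methylcyclopentyl]-3-(2-methyl-1,3-dioxolan-2-yl)cyclopentan-1-ol | O[C@@H]1CC[C@@H](C2(C)OCCO2)[C@H]1[C@H]1[C@H](O[Si](C)(C)C(C)(C)C)CC[C@H]1C | intermediate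
17 | dichloridobis(cyclopentadienyl)titanium, Cp2TiCl2 | [Cl-].[Cl-].[Ti+4].c1cc[cH-]c1.c1cc[cH-]c1 | starting material
18 | dimethylbis(cyclopentadienyl)titanium, Cp2TiMe2 | [CH3-].[CH3-].[Ti+4].c1cc[cH-]c1.c1cc[cH-]c1 | intermediate
19 | (2R,3R)-2-[(1S,2R,5R)-2-{[tert-butyl(dimethyl)silyl]oxy}-5-methylcyclopentyl]-3-(2-methyl-1,3-dioxolan-2-yl)cyclopentan-1-one | O=C1CC[C@@H](C2(C)OCCO2)[C@H]1[C@H]1[C@H](O[Si](C)(C)C(C)(C)C)CC[C@H]1C | intermediate
20 | tert-butyl(dimethyl){[(1R,2S,3R)-3-methyl-2-[(1R,5R)-2-methylidene-5-(2-methyl-1,3-dioxolan-2-yl)cyclopentyl]cyclopentyl]oxy}silane | C=C1CC[C@@H](C2(C)OCCO2)[C@H]1[C@H]1[C@H](O[Si](C)(C)C(C)(C)C)CC[C@H]1C | intermediate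
21 | (1R,2R,3R)-2-[(1S,2R,5R)-2-{[tert-butyl(dimethyl)silyl]oxy}-5-methylcyclopentyl]-1-(hydroxymethyl)-3-(2-methyl-1,3-dioxolan-2-yl)cyclopentan-1-ol | OC[C@@]1(O)CC[C@@H](C2(C)OCCO2)[C@H]1[C@H]1[C@H](O[Si](C)(C)C(C)(C)C)CC[C@H]1C | intermediate
22 | 1-[(1R,2R,3R)-3-hydroxy-2-[(1S,2R,5R)-2-hydroxy-5-methylcyclopentyl]-3-(hydroxymethyl)cyclopentyl]ethan-1-one | OC[C@@]1(O)CC[C@@H](C(C)=O)[C@H]1[C@H]1[C@H](O)CC[C@H]1C | intermediate
23 | 1-cyclopropylethan-1-one (cyclopropyl methyl ketone) | CC(=O)C1CC1 | starting material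
24 | 2-cyclopropylpropan-2-ol | CC(C)(O)C1CC1 | intermediate
25 | 5-bromo-2-methylpent-2-ene | CC(C)=CCCBr | intermediate
26 | (4-methylpent-3-en-1-yl)triphenylphosphonium bromide | CC(C)=CCC[P+](c1ccccc1)(c1ccccc1)c1ccccc1.[Br-] | intermediate
27 | (4-methylpent-3-en-1-ylidene)triphenylphosphorane | CC(C)=CCC=P(c1ccccc1)(c1ccccc1)c1ccccc1 | intermediate
28 | (1R,2S,3R)-2-[(1S,2R,5R)-2-hydroxy-5-methylcyclopentyl]-1-(hydroxymethyl)-3-[(2Z)-6-methylhepta-2,5-dien-2-yl]cyclopentan-1-ol | OC[C@@]1(O)CC[C@@H](/C(C)=C\CC=C(C)C)[C@H]1[C@H]1[C@H](O)CC[C@H]1C | intermediate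
29 | [(1R,2S,3R)-1-hydroxy-2-[(1S,2R,5R)-2-hydroxy-5-methylcyclopentyl]-3-[(2Z)-6-methylhepta-2,5-dien-2-yl]cyclopentyl]methyl acetate | CC(=O)OC[C@@]1(O)CC[C@@H](/C(C)=C\CC=C(C)C)[C@H]1[C@H]1[C@H](O)CC[C@H]1C | intermediate
30 | [(1R,2S,3R)-1-hydroxy-3-[(2Z)-6-methylhepta-2,5-dien-2-yl]-2-[(1S,2R)-2-methyl-5-oxocyclopentyl]cyclopentyl]methyl acetate | CC(=O)OC[C@@]1(O)CC[C@@H](/C(C)=C\CC=C(C)C)[C@H]1[C@H]1C(=O)CC[C@H]1C | intermediate
31 | [(1R,2S,3R)-3-[(2Z)-6-methylhepta-2,5-dien-2-yl]-2-[(1S,5R)-5-methyl-2-(trimethylsilyloxy)cyclopent-2-en-1-yl]-1-(trimethylsilyloxy)cyclopentyl]methyl acetate | CC(=O)OC[C@@]1(O[Si](C)(C)C)CC[C@@H](/C(C)=C\CC=C(C)C)[C@H]1[C@H]1C(O[Si](C)(C)C)=CC[C@H]1C | intermediate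
32 | [(1R,2S,3R)-3-[(2Z)-6-methylhepta-2,5-dien-2-yl]-2-[(1S,5R)-5-methyl-2-oxocyclopent-3-en-1-yl]-1-(trimethylsilyloxy)cyclopentyl]methyl acetate | CC(=O)OC[C@@]1(O[Si](C)(C)C)CC[C@@H](/C(C)=C\CC=C(C)C)[C@H]1[C@H]1C(=O)C=C[C@H]1C | intermediate
33 | [(1R,2S,3R)-1-hydroxy-2-[(1S,5R)-5-methyl-2-oxocyclopent-3-en-1-yl]-3-[(2Z)-6-methylhepta-2,5-dien-2-yl]cyclopentyl]methyl acetate | CC(=O)OC[C@@]1(O)CC[C@@H](/C(C)=C\CC=C(C)C)[C@H]1[C@H]1C(=O)C=C[C@H]1C | target

**Step count**
Total step count: 21.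
Longest linear sequence: 14 steps (steps 1–5, 9–12, 14, 15, 19–21). Steps 6–8, 13 and 16–18 are side branches.

**Steps most likely to fail**

Step 12 is the first. The alkene is tetrasubstituted and flanked by a secondary cyclopentyl group and a quaternary ketal carbon, so directed hydrogenation may be too slow. The fallback sets out from 14 and comes back at 19. Reduction of 14 with the enantiomeric (R)-2-methyl-CBS-oxazaborolidine and BH3·SMe2 gives the epimeric allylic alcohol (1S)-2-[(1S,2R,5R)-2-{[tert-butyl(dimethyl)silyl]oxy}-5-methylcyclopentyl]-3-(2-methyl-1,3-dioxolan-2-yl)cyclopent-2-en-1-ol F1. Esterification (t-BuCOCl, DMAP, pyridine) gives the pivalate (1S)-2-[(1S,2R,5R)-2-{[tert-butyl(dimethyl)silyl]oxy}-5-methylcyclopentyl]-3-(2-methyl-1,3-dioxolan-2-yl)cyclopent-2-en-1-yl 2,2-dimethylpropanoate F2. Heterogeneous hydrogenation (H2, 50 bar, Rh on Al2O3, EtOAc) is now under steric control and adds hydrogen to the face opposite the bulky ester. It gives the saturated pivalate (1S,2R,3R)-2-[(1S,2R,5R)-2-{[tert-butyl(dimethyl)silyl]oxy}-5-methylcyclopentyl]-3-(2-methyl-1,3-dioxolan-2-yl)cyclopentyl 2,2-dimethylpropanoate F3, with the same configuration at C2 and C3 as 16. Cleavage with i-Bu2AlH gives the alcohol (1S,2R,3R)-2-[(1S,2R,5R)-2-{[tert-butyl(dimethyl)silyl]oxy}-5-methylcyclopentyl]-3-(2-methyl-1,3-dioxolan-2-yl)cyclopentan-1-ol F4, the C1 epimer of 16. Dess–Martin oxidation of F4 gives ketone 19, where the route continues.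

Step 19 is the second. The Z/E ratio of a ketone Wittig reaction is uncertain, and the basic ylide can epimerise the cis-acetyl centre. The fallback sets out from 22 and comes back at 28; it is a Peterson olefination with a weakly basic organocerium reagent.
- (Phenylsulfanylmethyl)trimethylsilane is lithiated with n-BuLi to [phenylsulfanyl(trimethylsilyl)methyl]lithium F5 and alkylated with 1-bromo-3-methylbut-2-ene to trimethyl[4-methyl-1-(phenylsulfanyl)pent-3-en-1-yl]silane F6.
- Reductive lithiation with lithium 4,4′-di-tert-butylbiphenylide gives [4-methyl-1-(trimethylsilyl)pent-3-en-1-yl]lithium F7, and CeCl3 converts it into dichloro[4-methyl-1-(trimethylsilyl)pent-3-en-1-yl]cerium F8.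
- F8 (5 equiv, THF, −78 °C) adds to the ketone of 22 without enolising it and gives the β-hydroxysilanes (1R,2R,3R)-2-[(1S,2R,5R)-2-hydroxy-5-methylcyclopentyl]-1-(hydroxymethyl)-3-[2-hydroxy-6-methyl-3-(trimethylsilyl)hept-5-en-2-yl]cyclopentan-1-ol F9 as a mixture of diastereomers at the two new centres.
- The diastereomers are separated by relative configuration and each set is eliminated stereospecifically, one with KH (syn elimination) and the other with BF3·OEt2 (anti elimination), so that both converge on the (Z)-alkene 28.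

Step 21 is the third. The kinetic enolisation runs beside an acetate and a free tertiary hydroxyl, and divalent palladium may engage the skipped diene. The fallback sets out from ketone 30 and comes back at 32. The tertiary hydroxyl of 30 is capped under non-basic conditions (Me3SiOTf, 2,6-lutidine, CH2Cl2, −78 °C) to give [(1R,2S,3R)-3-[(2Z)-6-methylhepta-2,5-dien-2-yl]-2-[(1S,2R)-2-methyl-5-oxocyclopentyl]-1-(trimethylsilyloxy)cyclopentyl]methyl acetate F10. Kinetic deprotonation (LiN(i-Pr)2, THF, −78 °C) and trapping with PhSeBr gives the selenide [(1R,2S,3R)-3-[(2Z)-6-methylhepta-2,5-dien-2-yl]-2-[(1S,2R)-2-methyl-5-oxo-4-(phenylselanyl)cyclopentyl]-1-(trimethylsilyloxy)cyclopentyl]methyl acetate F11. Oxidation to the selenoxide (H2O2, pyridine, CH2Cl2, 0 °C) and spontaneous syn elimination give the silyl-protected enone 32 without palladium. The citric acid work-up of step 21 then gives 33.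

**Further compounds**
F1 | step 12 | (1S)-2-[(1S,2R,5R)-2-{[tert-butyl(dimethyl)silyl]oxy}-5-methylcyclopentyl]-3-(2-methyl-1,3-dioxolan-2-yl)cyclopent-2-en-1-ol | O[C@H]1CCC(C2(C)OCCO2)=C1[C@H]1[C@H](O[Si](C)(C)C(C)(C)C)CC[C@H]1C
F2 | step 12 | (1S)-2-[(1S,2R,5R)-2-{[tert-butyl(dimethyl)silyl]oxy}-5-methylcyclopentyl]-3-(2-methyl-1,3-dioxolan-2-yl)cyclopent-2-en-1-yl 2,2-dimethylpropanoate | CC(C)(C)C(=O)O[C@H]1CCC(C2(C)OCCO2)=C1[C@H]1[C@H](O[Si](C)(C)C(C)(C)C)CC[C@H]1C
F3 | step 12 | (1S,2R,3R)-2-[(1S,2R,5R)-2-{[tert-butyl(dimethyl)silyl]oxy}-5-methylcyclopentyl]-3-(2-methyl-1,3-dioxolan-2-yl)cyclopentyl 2,2-dimethylpropanoate | CC(C)(C)C(=O)O[C@H]1CC[C@@H](C2(C)OCCO2)[C@H]1[C@H]1[C@H](O[Si](C)(C)C(C)(C)C)CC[C@H]1C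
F4 | step 12 | (1S,2R,3R)-2-[(1S,2R,5R)-2-{[tert-butyl(dimethyl)silyl]oxy}-5-methylcyclopentyl]-3-(2-methyl-1,3-dioxolan-2-yl)cyclopentan-1-ol | O[C@H]1CC[C@@H](C2(C)OCCO2)[C@H]1[C@H]1[C@H](O[Si](C)(C)C(C)(C)C)CC[C@H]1C
F5 | step 19 | [phenylsulfanyl(trimethylsilyl)methyl]lithium | [Li]C(Sc1ccccc1)[Si](C)(C)C
F6 | step 19 | trimethyl[4-methyl-1-(phenylsulfanyl)pent-3-en-1-yl]silane (racemic) | CC(C)=CCC(Sc1ccccc1)[Si](C)(C)C
F7 | step 19 | [4-methyl-1-(trimethylsilyl)pent-3-en-1-yl]lithium | [Li]C(CC=C(C)C)[Si](C)(C)C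
F8 | step 19 | dichloro[4-methyl-1-(trimethylsilyl)pent-3-en-1-yl]cerium | Cl[Ce](Cl)C(CC=C(C)C)[Si](C)(C)C
F9 | step 19 | (1R,2R,3R)-2-[(1S,2R,5R)-2-hydroxy-5-methylcyclopentyl]-1-(hydroxymethyl)-3-[2-hydroxy-6-methyl-3-(trimethylsilyl)hept-5-en-2-yl]cyclopentan-1-ol (diastereomers at the two new centres) | OC[C@@]1(O)CC[C@@H](C(C)(O)C(CC=C(C)C)[Si](C)(C)C)[C@H]1[C@H]1[C@H](O)CC[C@H]1C
F10 | step 21 | [(1R,2S,3R)-3-[(2Z)-6-methylhepta-2,5-dien-2-yl]-2-[(1S,2R)-2-methyl-5-oxocyclopentyl]-1-(trimethylsilyloxy)cyclopentyl]methyl acetate | CC(=O)OC[C@@]1(O[Si](C)(C)C)CC[C@@H](/C(C)=C\CC=C(C)C)[C@H]1[C@H]1C(=O)CC[C@H]1C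
F11 | step 21 | [(1R,2S,3R)-3-[(2Z)-6-methylhepta-2,5-dien-2-yl]-2-[(1S,2R)-2-methyl-5-oxo-4-(phenylselanyl)cyclopentyl]-1-(trimethylsilyloxy)cyclopentyl]methyl acetate (epimers at the selenium-bearing carbon) | CC(=O)OC[C@@]1(O[Si](C)(C)C)CC[C@@H](/C(C)=C\CC=C(C)C)[C@H]1[C@H]1C(=O)C([Se]c2ccccc2)C[C@H]1C
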